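The vessel holds starting material, protic impurity and enzyme, closed and stirred, and I ask how the rate at 50 % conversion answers to the enzyme charged.

| setting | amber | violet | ochre | flask |
|---|---|---|---|---|
| starting material | 0.10 M | 0.10 M | 0.15 M | 0.10 M |
| protic impurity | 2.5 mM | 3.8 mM | 5 mM | 5.00 mM |
| enzyme | 10 µM | 10 µM | 10 µM | 10 µM |
| remark | run made earlier | run made earlier | run made earlier |  |

- amber (time / min: product / %, starting material / %): 1.00: 6, 94; 2.50: 9, 83; 6.00: 28, 69; 15.0: 59, 43
- violet (time / min: product / %, starting material / %): 4.00: 18, 76; 8.00: 35, 61; 10.0: 45, 56; 15.0: 54, 37
- ochre (time / min: product / %, starting material / %): 4.00: 17, 80; 8.00: 27, 65; 10.0: 38, 57; 15.0: 50, 48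

(readings scatter by 2 percentage points)

- apparent order in enzyme when 50 % of the starting material are converted (percent change of the rate of making product for one percent more enzyme charged)

- what was read earlier has a scatter of 2 percentage points, one standard deviation
- reactions considered so far: starting material + protic impurity -> quenched substrate; starting material + enzyme -> product + enzyme; enzyme -> spent catalyst
- no earlier run changes the charge of enzyme; that part of a forecast is a guess

How much starting material reaches the enzyme? I take the quench as fast and one to one; protic impurity is charged at less than starting material, which makes it the limiting reagent of the quench, so I reckon that this flask leaves 95.0 % of the starting material free.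

How long does this flask need? In the amber run, free starting material falls with a constant of 0.0576 /min up to 6.00 min and 0.0546 /min up to 15.0 min. With the second constant, I expect 50 % conversion after 11.8 min.

How much enzyme dies on the way? The amber drift reads as decay of 0.0121 /min, a weak reading, since the violet constant rises from 0.0589 /min to 0.0637 /min. Decay constant times time to that conversion is the decay toll, 0.142. If the time goes as one over the enzyme charge, a fixed conversion is reached sooner with more enzyme, and the order is one plus the toll. My reckoning gives 1.14, and no run tests that assumption.

The forecast differs, at 1.05, reasoning that “More enzyme reaches 50% sooner, with less decay”.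

The flask gives 1.2, and the forecast stands within its margin.

    starting material + protic impurity → quenched substrate (k = 0.200 /M/s)
    starting material + enzyme → product + enzyme, rate k2*[starting material]*[enzyme]/(1 + ([starting material]/Km2)) (0.160 M, k = 150 /M/s)
    enzyme → spent catalyst (k = 2.30 × 10⁻⁴ /s)

In this flask the quench ran while protic impurity lasted, with a half-life of 0.81 min at 5.02 min, and at 6.00 min 0.292 % of the impurity charge remained beside quenched substrate at 4.99 % of the starting material charged. Enzyme made product and decayed, standing at 92.1 % of its charge at 6.00 min and 84.7 % at 12.0 min, and the flask reached 50 % conversion at 11.0 min, where the decay toll from the hidden constant is 0.152.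

The numbers in the tables come from a simulation from invented constants; scatter was added.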